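At early times a rate can be read straight from one reading, so that is where we start on these runs.

| setting | oak | cedar | elm | maple | larch |
|---|---|---|---|---|---|
| starting material | 0.150 M | 0.0750 M | 0.450 M | 0.150 M | 0.150 M |
| reagent | 0.180 M | 0.105 M | 0.180 M | 0.180 M | 0.0590 M |
| catalyst | 0.00300 M | 0.00300 M | 0.00300 M | 0.00900 M | 0.00150 M |
| time |  |  |  |  | 80 min |

| oak run: time / min | oak run: [product] / M | cedar run: time / min | cedar run: [product] / M | elm run: time / min | elm run: [product] / M | maple run: time / min | maple run: [product] / M |
|---|---|---|---|---|---|---|---|
| 11 | 0.0064 | 11 | 0.0021 | 11 | 0.0153 | 11 | 0.0114 |
| 23 | 0.0149 | 23 | 0.0038 | 23 | 0.0478 | 23 | 0.0248 |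
| 34 | 0.0227 | 34 | 0.0036 | 34 | 0.0856 | 34 | 0.0383 |
| 46 | 0.0314 | 46 | 0.0107 | 46 | 0.1236 | 46 | 0.0532 |
| 57 | 0.0439 | 57 | 0.0084 | 57 | 0.1478 | 57 | 0.0644 |
| 69 | 0.0539 | 69 | 0.0132 | 69 | 0.1630 | 69 | 0.0758 |
| 80 | 0.0639 | 80 | 0.0153 | 80 | 0.1700 | 80 | 0.0883 |

(each reading ± 0.001 M)

- Overall: starting material + reagent -> product, with catalyst as catalyst.
- Constant volume, constant temperature.
- Readings of a species count what is bound in complexes too.
- An order is taken over about fifteen percent of the charge, up and down.

1. reaction order in [starting material] at the outset, round the charge of the oak run, defined at two percent of the starting material turned into product (one fixed amount of product, the same in the runs compared)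
2. reaction order in [catalyst] at the outset, round the charge of the oak run, defined at two percent of the starting material turned into product
3. the cedar run starts with 0.0750 M less of starting material and of reagent than the oak run, and with no product. Compared where both hold the same amount of starting material, once fifteen percent of what the cedar run was charged with has turned into product, is the cedar run faster, slower or alike (within a tenth)?
4. product in the larch run at 80 min, as a share of the starting material charged

Oak and maple differ in c(catalyst) by a factor of 3.00. At 11 min oak holds 0.0064 M of product and maple 0.0114 M, a ratio of 1.78. In logarithms this gives an order of 0.525. But that is a chord across the whole factor, and the order is asked close round oak's charge. A catalyst working through its own sites gives a rate in proportion to it, so an order well under one suggests a second part of the rate that ignores the catalyst. The rate is then a sum, and its slope in logarithms changes along the way. So we carry the catalyst share: the fraction of oak's rate that is in proportion to c(catalyst), which equals the local order. Maple's charge adds twice that share to oak's rate, so the pair gives 0.391. The objection is scatter: with the stated error on both readings, this share is good to 0.160 either way.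

Now larch. Its catalyst is half of oak's, so the share says 0.805 of oak's rate remains. Does reagent count at the first power? The cedar run changes c(reagent) but also c(starting material), so its readings do not separate the two, and we take the first power as an assumption, not as a reading. From oak's early rate of 5.82 × 10⁻⁴ M/min, larch makes 0.0123 M by 80 min. But reagent is larch's limiting reagent, 0.0590 M against 0.150 M of starting material, and its mean falls by 10.4% over the run. That brings the estimate to 0.0110 M, or 7.33%. Another objection: oak's rate climbs later, to 9.09 × 10⁻⁴ M/min in its last stretch, as product builds. Yet oak's early rate already holds a mean product near 0.00320 M, and larch's mean is near 0.00550 M, so we let that gap stand.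

The forecast, made from these same runs, gives an order in starting material of 0.75 (0.55 to 0.95) and in catalyst of 0.55 (0.42 to 0.7). It calls cedar slower and puts larch at 7.5% (5.5% to 10%). Its catalyst order rests on maple being “about 1.85 times oak for three times the catalyst”. Our share stands lower than that order.

The flask gives orders of 0.72 in starting material and 0.45 in catalyst, cedar slower at 0.30 of oak's rate, and larch 7.27%, against the 7.33% our share gave.

    catalyst + starting material ⇌ catalyst-substrate complex, settled at all times (12.80 /M)
    catalyst-substrate complex + reagent → product + catalyst (0.6900 /M/min)
    starting material + reagent → product (0.007800 /M/min)
    starting material + reagent + product → 2 product (1.050 /M²/min)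

Maple's rate over oak's at equal product is 1.9. As a chord in logarithms that is 0.579, but as a catalyst share it is 0.445, beside our reading of 0.391. The order in catalyst stands at 0.45 due to the conversion of starting material and reagent without catalyst: in the run with that conversion taken away, the order is 0.74.

(The runs are calculated for an exercise.)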